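## Structural features

The target is a C10 halogenated monoterpene on one cyclohexane ring. Numbering used throughout: C1 bears the acetate, C2 is the ring methylene, C3 bears bromine, C4 the two methyl groups, C5 chlorine, C6 is the ring carbon of the exocyclic C6=C7 double bond, and C7 carries the bromomethyl carbon C8. The stereocentres C1 (S), C3 (R) and C5 (R) alternate around the ring and are never bonded to one another, but C3 and C5 both flank the quaternary C4, and C1 and C5 both flank C6. The acetate and the C3 bromine are cis, the C5 chlorine is trans to both, and C8 lies on the C5 side of the alkene (Z). This geometry puts A(1,3) strain between C8 and any equatorial group on C5, so the chlorine should sit axial with the C1 and C3 substituents equatorial. The fragile functions are the primary allylic bromide at C8 (substitution, SN2′, base), the secondary allylic chloride at C5 (ionisation, allylic shift), the allylic acetate, and the neopentyl secondary bromide at C3, which invites elimination while it is being made. The real difficulty is the quaternary C4 between two heteroatom-bearing stereocentres: C3–C4 is the most hindered ring bond, and a C–Br bond must later be made by substitution next to it. The key step uses exactly this feature: because C4 lies between C3 and C5, an isopropenyl ketone at C5 is a masked, regiochemically unambiguous dimethyl enolate at C4 that can close the ring onto a C3 aldehyde, making the C3–C4 bond, the quaternary centre and the C3 carbinol centre together.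

## Logic of the disconnections

**25 ⇒ 23 (C8–Br).** The primary allylic C–Br bond is cut first, because this function cannot survive fluoride, amine bases or oxidants. The precursor 23 has a plain allylic alcohol and everything else in final form. The forward step must be a cold, neutral bromination that substitutes directly at C8, without allylic shift and without exchanging the C5 chloride.

**23 ⇒ 22 ⇒ 21 ⇒ 20 (C8–O benzyl ether bond, C1–O acyl bond, C1–O–Si bond).** These are protecting-group cuts. The acetate is placed on C1 while C8 is still masked, so that neither fluoride nor the acylation catalyst meets an allylic bromide. This leads back to 20, whose oxygens carry the same two ethers as every intermediate since 9. The forward steps need a desilylation too weakly basic and nucleophilic to touch the allylic chloride, and an oxidative ether cleavage that stops at the allylic alcohol.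

**20 ⇒ 18 (C5–Cl).** The chlorine is trans to the C1 and C3 substituents, so it is traced to the all-cis alcohol 18 by substitution with inversion. In 18 this is the only hydroxyl, so no chemoselectivity has to be built in, and a strained equatorial C–O bond becomes an unstrained axial C–Cl bond. The forward step must substitute at C5 and not at C7.

**18 ⇒ 17 (C5–H).** Removing the carbinol hydrogen returns the ketone that the ring closure leaves at C5, and one stereocentre disappears. Forward, hydride must add 1,2 to the enone, from the face opposite the pseudoaxial C4 methyl group.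

**17 ⇒ 15 (C3–Br).** The equatorial bromide, cis to the C1 oxygen, is traced to the axial, trans alcohol of 15 by substitution with inversion. The cut is placed at the ketone stage for three reasons: only one hydroxyl is present, no allylic halide yet exists that bromide could scramble, and the C5 carbonyl disfavours cationic rearrangement. The price is an SN2 reaction at a neopentyl carbon that must outrun elimination toward C2.

**15 ⇒ 12 (C3–C4, the key cut).** Cutting the most hindered ring bond opens the ring to an acyclic aldehyde with a cross-conjugated dienone. The quaternary centre, the ring and the C3 stereocentre all vanish, leaving one stereocentre (C1) and one defined alkene. Forward, an enolate must be generated only at C4, with an enolisable aldehyde and a second enone present. Hydride addition to the isopropenyl terminus does this where deprotonation could not.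

**12 ⇒ 11 (the two C–O bonds of the C3 acetal).** The aldehyde is β to a silyloxy group and shares the molecule with two enones, so it should exist only just before ring closure. The acetal carries C3 safely through organometallic and palladium steps. The hydrolysis must be mild enough not to eliminate silanol or cleave the silyl ether.

**11 ⇒ 9 + 10 (C5–C6).** Cutting the acyl–alkenyl bond splits the dienone into an alkenylstannane and a purchased acid chloride. The C6=C7 geometry is then a property of 9 alone. Forward, tin-to-palladium transfer at an α-branched stannane must be fast enough to beat protodestannylation, and must proceed with retention.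

**9 ⇒ 8 ⇒ 7 (C6–Sn and C7–H; O–Si).** The trisubstituted alkene is traced to an alkyne by formal anti addition of H–Sn. Anti addition puts tin, and hence the later C5, cis to C8. The free C1 hydroxyl of 7 is needed to steer tin to C6, so silylation follows the hydrostannation. The demand is complete regio- and anti-selectivity.

**7 ⇒ 6 (C1–H).** The only stereocentre not set by the substrate is traced to a prochiral alkynyl ketone. Catalytic asymmetric transfer hydrogenation must give the S carbinol without reducing the alkyne and without base that would eliminate methanol from the β-acetal.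

**6 ⇒ 3 + 2 (C1–C6), then 2 ⇒ 1 (C1–N).** The ynone is cut at the acyl–alkynyl bond into the acetylide of 3 and the acylating agent 2, made in one step from 1. Both fragments are purchased or one step away. The forward step must add the acetylide once only.

## Other disconnections considered

**Alternative 1:** The cut is at the two C–O bonds C5–O and C8–O, which are traced to the ends of a C5=C6–C7=C8 diene in the cyclohexenol A1 (trans-5-silyloxy-4,4-dimethyl-2-vinylcyclohex-2-en-1-ol). Forward, singlet oxygen would add across the diene in a [4+2] sense on the face of the C1 hydroxyl, guided by hydrogen bonding, to give the bicyclic endoperoxide A2. Reduction of the O–O bond would then expose hydroxyls at C5 and C8.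
- In its favour: the C6=C7 geometry is enforced by the six-membered peroxide ring and cannot come out wrong, which is at least the equal of the chosen plan and arguably better. Two oxygen functions arrive in one metal-free step, and the C5 oxygen comes out cis to C1, as the later inversion to chloride requires.
- Against it: the carbon skeleton is untouched. A1 already contains the ring, the quaternary C4 and the C3 stereocentre, so the hardest construction is only moved elsewhere. The ene reaction at the C1–H competes. The endoperoxide is base-labile (Kornblum–DeLaMare rearrangement) and a handling hazard. After O–O cleavage, four oxygens must be told apart.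
- Comparison: structurally it solves the oxygenation pattern and the alkene but not the C3–C4 bond. Mechanistically it is a predictable pericyclic step. In step economy it should be longer once the synthesis of A1 is counted, and it shares the neopentyl substitution at C3.

**Alternative 2:** Two ring bonds are cut, C5–C6 and C2–C3, giving the ynone A3 (5-silyloxypent-3-yn-2-one) and the dialdehyde A4 (2,2-dimethylpropanedial). Forward, a chiral bisphosphine copper hydride would reduce A3 to a copper allenolate whose C6 attacks one formyl group of A4. The methyl ketone would then close onto the second formyl group to give the dihydroxy ketone A5.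
- In its favour: two skeletal bonds, the ring and the quaternary-flanking stereocentres from two small achiral fragments in one operation. In convergence and step count this is better than the chosen plan. Its absolute control is catalytic, which equals the chosen plan.
- Against it: three selectivities must hold at once, namely the choice between enantiotopic formyl faces, the alkylidene geometry (C8 cis to C5), and the relative configuration of the second aldol. The second aldol needs a methyl-ketone enolate that hydride chemistry does not supply, so the cascade may need a separate base. A4 is hydrate-prone and open to deformylation. A5 has hydrogens on C2 and can dehydrate, whereas 15 cannot because C4 is quaternary. A5 also needs a stereoselective C1 reduction and differentiation of three secondary oxygens.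
- Comparison: structurally more ambitious and shorter on paper. Mechanistically much less secure than a single intramolecular closure with one new stereocentre. The step advantage would probably be spent on protecting-group traffic.

**Alternative 3:** The cut is at C1–C6, giving the open-chain ynal A6, with aldehyde at C1, alkyne C6≡C7 and the C3 and C5 oxygens already in place. Forward, zerovalent nickel (Ni(cod)2 with a phosphine or carbene ligand) and Et3SiH would couple aldehyde and alkyne through an oxanickelacycle. The ring closes 6-exo-dig and hydrogen is delivered to C7 cis to C1, giving the tris-silyl ether A7 with the target alkene geometry.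
- In its favour: this reductive ynal cyclisation is a well-established reaction class, equal in reliability to the chosen key step. It sets ring and alkene geometry in a single step, which is better than setting the geometry three steps earlier. A7 emerges with every oxygen differently protected, which is better orthogonality than in the chosen route.
- Against it: A6 needs the quaternary C4 placed between two carbinol stereocentres in an open chain, which means two separate asymmetric operations. C1 is set by the substrate and comes out epimeric, so the endgame needs three inversions (C1 by Mitsunobu reaction with acetic acid, C3, C5) against two in the chosen plan. The neopentyl substitution at C3 is the same.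
- Comparison: structurally it leaves the hardest centre, C4, to acyclic chemistry. Mechanistically it is sound. In step economy it should be the longest of the four.

Key step: step 8

Remark: the sense of induction in step 3 is assigned by analogy between alkynyl and aryl ketones (the alkyne takes the place of the aryl group); if the roles were exchanged, the (R,R) catalyst would be used.

## Route

Step 1
Reactants: 1 methyl 3,3-dimethoxypropanoate
Product: 2 N-methoxy-N-methyl-3,3-dimethoxypropanamide
Conditions: MeNHOMe·HCl, i-PrMgCl, THF, −20 °C
Reagents that add atoms: N,O-dimethylhydroxylamine hydrochloride, CNOC.Cl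
Why: Ester aminolysis by the magnesium amide of N,O-dimethylhydroxylamine (first half of the Weinreb ketone synthesis); the low temperature and the weakly basic amide should leave the acetal and the C2 methylene alone.

Step 2
Reactants: 3 1-methoxy-4-[(prop-2-yn-1-yloxy)methyl]benzene; 2 N-methoxy-N-methyl-3,3-dimethoxypropanamide
Product: 6 1,1-dimethoxy-6-(4-methoxybenzyloxy)hex-4-yn-3-one, via lithium acetylide 4 (not isolated), via lithium aminal adduct 5 (not isolated)
Conditions: n-BuLi, THF, −78 °C; then 2, −78 → −20 °C; cold aq NH4Cl
Reagents that add atoms: none
Why: Weinreb ketone synthesis: acetylide 4 adds once because the chelated adduct 5 persists until the cold acidic quench, which should also keep the released amine from adding to the ynone.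

Step 3
Reactants: 6 1,1-dimethoxy-6-(4-methoxybenzyloxy)hex-4-yn-3-one
Product: 7 (3S)-1,1-dimethoxy-6-(4-methoxybenzyloxy)hex-4-yn-3-ol
Conditions: Ru[(S,S)-TsNCH(Ph)CH(Ph)NH](p-cymene) (1 mol%), i-PrOH, rt
Reagents that add atoms: none
Why: Noyori asymmetric transfer hydrogenation of an alkynyl ketone; the (S,S) catalyst should deliver hydride to the face that gives the 3S carbinol, the triple bond is not reduced, and the base-free medium should avoid β-elimination of methanol.

Step 4
Reactants: 7 (3S)-1,1-dimethoxy-6-(4-methoxybenzyloxy)hex-4-yn-3-ol
Product: 8 (3S,4Z)-1,1-dimethoxy-6-(4-methoxybenzyloxy)-4-(tributylstannyl)hex-4-en-3-ol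
Conditions: [Cp*RuCl]4 (2.5 mol%), Bu3SnH, CH2Cl2, rt
Reagents that add atoms: tributyltin hydride, CCCC[SnH](CCCC)CCCC
Why: Ruthenium-catalysed trans-hydrostannation of a propargylic alcohol; hydrogen bonding of the free hydroxyl to the chloride ligand should steer tin to the proximal alkyne carbon, and anti addition places tin cis to the CH2O group (Z).

Step 5
Reactants: 8 (3S,4Z)-1,1-dimethoxy-6-(4-methoxybenzyloxy)-4-(tributylstannyl)hex-4-en-3-ol
Product: 9 (3S,4Z)-3-(tert-butyldimethylsilyloxy)-1,1-dimethoxy-6-(4-methoxybenzyloxy)-4-(tributylstannyl)hex-4-ene
Conditions: TBSCl, imidazole, DMF, rt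
Reagents that add atoms: tert-butyldimethylsilyl chloride, CC(C)(C)[Si](C)(C)Cl
Why: Standard silylation of a secondary alcohol; the non-acidic medium keeps the alkenyl–tin bond and the acetal, which a silyl triflate would endanger.

Step 6
Reactants: 9 (3S,4Z)-3-(tert-butyldimethylsilyloxy)-1,1-dimethoxy-6-(4-methoxybenzyloxy)-4-(tributylstannyl)hex-4-ene; 10 2-methylprop-2-enoyl chloride
Product: 11 (3S,4Z)-3-(tert-butyldimethylsilyloxy)-1,1-dimethoxy-6-(4-methoxybenzyloxy)-4-(2-methylprop-2-enoyl)hex-4-ene
Conditions: Pd2(dba)3 (2.5 mol%), P(2-furyl)3 (10 mol%), CuI (10 mol%), BHT (trace), THF, 50 °C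
Reagents that add atoms: none
Why: Stille acylation (palladium-catalysed ketone synthesis from an acid chloride and an alkenylstannane) with retention of alkene geometry; the weakly donating phosphine and CuI should speed tin-to-metal transfer at the α-branched stannane, and the inhibitor suppresses polymerisation.

Step 7
Reactants: 11 (3S,4Z)-3-(tert-butyldimethylsilyloxy)-1,1-dimethoxy-6-(4-methoxybenzyloxy)-4-(2-methylprop-2-enoyl)hex-4-ene
Product: 12 (3S,4Z)-3-(tert-butyldimethylsilyloxy)-6-(4-methoxybenzyloxy)-4-(2-methylprop-2-enoyl)hex-4-enal
Conditions: TsOH·H2O (5 mol%), acetone/H2O (10:1), 0 °C → rt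
Reagents that add atoms: water, O
Why: Acid-catalysed acetal hydrolysis; a dimethyl acetal of an aliphatic aldehyde cleaves far faster than a secondary silyl ether or a 4-methoxybenzyl ether, and the low temperature should keep the β-silyloxy aldehyde from eliminating (12 is used at once).

Step 8
Reactants: 12 (3S,4Z)-3-(tert-butyldimethylsilyloxy)-6-(4-methoxybenzyloxy)-4-(2-methylprop-2-enoyl)hex-4-enal
Product: 15 (3S,5S,6Z)-5-(tert-butyldimethylsilyloxy)-3-hydroxy-6-[2-(4-methoxybenzyloxy)ethylidene]-2,2-dimethylcyclohexan-1-one, via copper enolate 13 (not isolated), via copper aldolate 14 (not isolated)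
Conditions: [(Ph3P)CuH]6 (0.25 equiv), degassed toluene, −40 → 0 °C; aq NH4Cl
Reagents that add atoms: none
Why: Copper hydride reductive aldol cyclisation: hydride adds to the unsubstituted CH2 of the isopropenyl enone to give copper enolate 13, whose only nucleophilic carbon is C4, and 13 adds to the tethered aldehyde to give aldolate 14, protonated on work-up. The closest known reaction type is the conjugate reduction–aldol ring closure of enones tethered to aldehydes or ketones with this hexameric phosphine copper hydride, together with copper hydride reductive aldol closures of unsaturated esters and amides in which the acyl carbon becomes a ring member. The ring closes in the 6-(enolendo)-exo-trig mode by forming C3–C4. The new stereocentre C3 should be set by a chair transition state in which copper bridges the enolate oxygen and the aldehyde oxygen, which holds the C3–O bond axial while the C1 silyl ether sits equatorial, giving the trans (3S) alcohol. Chemoselectivity between the two enones that share the carbonyl is secured by the unhindered terminal CH2 against the trisubstituted, β-branched C6=C7, and conjugate reduction should be faster than 1,2-reduction of the aldehyde at low temperature. The product cannot dehydrate because C4 has no hydrogen, and the neutral medium leaves the C6=C7 geometry and both ethers untouched.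

Step 9
Reactants: 15 (3S,5S,6Z)-5-(tert-butyldimethylsilyloxy)-3-hydroxy-6-[2-(4-methoxybenzyloxy)ethylidene]-2,2-dimethylcyclohexan-1-one
Product: 17 (3R,5S,6Z)-3-bromo-5-(tert-butyldimethylsilyloxy)-6-[2-(4-methoxybenzyloxy)ethylidene]-2,2-dimethylcyclohexan-1-one, via C3 oxyphosphonium bromide 16 (not isolated)
Conditions: CBr4, PPh3, CH2Cl2, 0 °C → rt
Reagents that add atoms: carbon tetrabromide, BrC(Br)(Br)Br
Why: Appel bromination: the axial C3 hydroxyl is activated as 16 and displaced by bromide with inversion, giving the equatorial bromide cis to the C1 oxygen; inversion of axial neopentylic cyclohexanols to equatorial bromides under these conditions is a known, if elimination-prone, transformation, and the C5 carbonyl should hold back ionisation and methyl shift.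

Step 10
Reactants: 17 (3R,5S,6Z)-3-bromo-5-(tert-butyldimethylsilyloxy)-6-[2-(4-methoxybenzyloxy)ethylidene]-2,2-dimethylcyclohexan-1-one
Product: 18 (1S,3R,5S,6E)-3-bromo-5-(tert-butyldimethylsilyloxy)-6-[2-(4-methoxybenzyloxy)ethylidene]-2,2-dimethylcyclohexan-1-ol
Conditions: NaBH4, CeCl3·7H2O, MeOH, −78 °C
Reagents that add atoms: none
Why: Luche reduction (1,2-selective for enones); hydride should enter C5 axially, from the face opposite the pseudoaxial C4 methyl group, which puts the new hydroxyl cis to the C1 and C3 substituents.

Step 11
Reactants: 18 (1S,3R,5S,6E)-3-bromo-5-(tert-butyldimethylsilyloxy)-6-[2-(4-methoxybenzyloxy)ethylidene]-2,2-dimethylcyclohexan-1-ol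
Product: 20 tert-butyl{[(1S,2Z,3R,5R)-5-bromo-3-chloro-2-[2-(4-methoxybenzyloxy)ethylidene]-4,4-dimethylcyclohexyl]oxy}dimethylsilane, via C5 oxyphosphonium chloride 19 (not isolated)
Conditions: PPh3, Cl3CC(O)CCl3, CH2Cl2, 0 °C
Reagents that add atoms: hexachloroacetone, ClC(Cl)(Cl)C(=O)C(Cl)(Cl)Cl
Why: Appel-type chlorination with triphenylphosphine and hexachloroacetone, a combination that converts allylic alcohols into chlorides with inversion and without allylic shift; chloride displaces 19 from the axial direction, and the change from equatorial oxygen to axial chlorine relieves the A(1,3) strain with C8.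

Step 12
Reactants: 20 tert-butyl{[(1S,2Z,3R,5R)-5-bromo-3-chloro-2-[2-(4-methoxybenzyloxy)ethylidene]-4,4-dimethylcyclohexyl]oxy}dimethylsilane
Product: 21 (1S,2Z,3R,5R)-5-bromo-3-chloro-2-[2-(4-methoxybenzyloxy)ethylidene]-4,4-dimethylcyclohexan-1-ol
Conditions: HF·pyridine, pyridine/THF, 0 °C → rt
Reagents that add atoms: none
Why: Acidic fluoride desilylation; buffered HF·pyridine cleaves the secondary silyl ether and is too weakly basic and nucleophilic to attack the hindered allylic chloride or the equatorial bromide, which has no anti-periplanar hydrogen.

Step 13
Reactants: 21 (1S,2Z,3R,5R)-5-bromo-3-chloro-2-[2-(4-methoxybenzyloxy)ethylidene]-4,4-dimethylcyclohexan-1-ol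
Product: 22 (1S,2Z,3R,5R)-5-bromo-3-chloro-2-[2-(4-methoxybenzyloxy)ethylidene]-4,4-dimethylcyclohexyl acetate
Conditions: Ac2O, pyridine, DMAP (cat.), CH2Cl2, 0 °C → rt
Reagents that add atoms: acetic anhydride, CC(=O)OC(C)=O
Why: DMAP-catalysed acetylation of the equatorial allylic C1 alcohol; the C1–O bond is not broken, so the configuration is kept.

Step 14
Reactants: 22 (1S,2Z,3R,5R)-5-bromo-3-chloro-2-[2-(4-methoxybenzyloxy)ethylidene]-4,4-dimethylcyclohexyl acetate
Product: 23 (1S,2Z,3R,5R)-5-bromo-3-chloro-2-(2-hydroxyethylidene)-4,4-dimethylcyclohexyl acetate
Conditions: DDQ, CH2Cl2/pH 7 phosphate buffer (10:1), 0 °C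
Reagents that add atoms: none
Why: Oxidative cleavage of the 4-methoxybenzyl ether with DDQ in wet solvent; buffer, low temperature and a small excess should spare the acetate and both halides and prevent over-oxidation of the allylic alcohol.

Step 15
Reactants: 23 (1S,2Z,3R,5R)-5-bromo-3-chloro-2-(2-hydroxyethylidene)-4,4-dimethylcyclohexyl acetate
Product: 25 (1S,2Z,3R,5R)-5-bromo-2-(2-bromoethylidene)-3-chloro-4,4-dimethylcyclohexyl acetate, via C8 oxyphosphonium bromide 24 (not isolated)
Conditions: CBr4, PPh3, CH2Cl2, −20 → 0 °C
Reagents that add atoms: carbon tetrabromide, BrC(Br)(Br)Br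
Why: Appel bromination of the primary allylic alcohol via 24; direct SN2 at the primary C8 should outrun SN2′ attack at the fully substituted C6, and is fast enough at low temperature to leave the hindered C5 chloride unexchanged.

## Compound list

1 | methyl 3,3-dimethoxypropanoate | COC(=O)CC(OC)OC | starting material
2 | N-methoxy-N-methyl-3,3-dimethoxypropanamide | CON(C)C(=O)CC(OC)OC | intermediate
3 | 1-methoxy-4-[(prop-2-yn-1-yloxy)methyl]benzene | C#CCOCc1ccc(OC)cc1 | starting material
4 | [3-(4-methoxybenzyloxy)prop-1-yn-1-yl]lithium (lithium acetylide of 3) | [Li]C#CCOCc1ccc(OC)cc1 | intermediate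
5 | lithium 3-[methoxy(methyl)amino]-1,1-dimethoxy-6-(4-methoxybenzyloxy)hex-4-yn-3-olate (tetrahedral adduct, C3 not controlled) | COC(OC)CC(O[Li])(N(C)OC)C#CCOCc1ccc(OC)cc1 | intermediate
6 | 1,1-dimethoxy-6-(4-methoxybenzyloxy)hex-4-yn-3-one | COC(OC)CC(=O)C#CCOCc1ccc(OC)cc1 | intermediate
7 | (3S)-1,1-dimethoxy-6-(4-methoxybenzyloxy)hex-4-yn-3-ol | COC(OC)C[C@H](O)C#CCOCc1ccc(OC)cc1 | intermediate
8 | (3S,4Z)-1,1-dimethoxy-6-(4-methoxybenzyloxy)-4-(tributylstannyl)hex-4-en-3-ol | COC(OC)C[C@H](O)/C([Sn](CCCC)(CCCC)CCCC)=C/COCc1ccc(OC)cc1 | intermediate
9 | (3S,4Z)-3-(tert-butyldimethylsilyloxy)-1,1-dimethoxy-6-(4-methoxybenzyloxy)-4-(tributylstannyl)hex-4-ene | COC(OC)C[C@H](O[Si](C)(C)C(C)(C)C)/C([Sn](CCCC)(CCCC)CCCC)=C/COCc1ccc(OC)cc1 | intermediate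
10 | 2-methylprop-2-enoyl chloride (methacryloyl chloride) | CC(=C)C(=O)Cl | starting material
11 | (3S,4Z)-3-(tert-butyldimethylsilyloxy)-1,1-dimethoxy-6-(4-methoxybenzyloxy)-4-(2-methylprop-2-enoyl)hex-4-ene | COC(OC)C[C@H](O[Si](C)(C)C(C)(C)C)/C(C(=O)C(C)=C)=C/COCc1ccc(OC)cc1 | intermediate
12 | (3S,4Z)-3-(tert-butyldimethylsilyloxy)-6-(4-methoxybenzyloxy)-4-(2-methylprop-2-enoyl)hex-4-enal | O=CC[C@H](O[Si](C)(C)C(C)(C)C)/C(C(=O)C(C)=C)=C/COCc1ccc(OC)cc1 | intermediate
13 | copper enolate of 12: O–Cu on C5, C4=C5 double bond carrying both methyl groups, C1 (S) and the C6=C7 geometry as in 12 (phosphine on copper not drawn) | O=CC[C@H](O[Si](C)(C)C(C)(C)C)/C(C(O[Cu])=C(C)C)=C/COCc1ccc(OC)cc1 | intermediate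
14 | copper aldolate of 15: O–Cu on C3, otherwise as 15 (phosphine on copper not drawn) | CC(C)(C)[Si](C)(C)O[C@H]1C[C@H](O[Cu])C(C)(C)C(=O)/C1=C\COCc2ccc(OC)cc2 | intermediate
15 | (3S,5S,6Z)-5-(tert-butyldimethylsilyloxy)-3-hydroxy-6-[2-(4-methoxybenzyloxy)ethylidene]-2,2-dimethylcyclohexan-1-one | CC(C)(C)[Si](C)(C)O[C@H]1C[C@H](O)C(C)(C)C(=O)/C1=C\COCc2ccc(OC)cc2 | intermediate
16 | C3-O-triphenylphosphonium bromide of 15 (configuration as 15) | CC(C)(C)[Si](C)(C)O[C@H]1C[C@H](O[P+](c2ccccc2)(c2ccccc2)c2ccccc2)C(C)(C)C(=O)/C1=C\COCc2ccc(OC)cc2.[Br-] | intermediate
17 | (3R,5S,6Z)-3-bromo-5-(tert-butyldimethylsilyloxy)-6-[2-(4-methoxybenzyloxy)ethylidene]-2,2-dimethylcyclohexan-1-one | CC(C)(C)[Si](C)(C)O[C@H]1C[C@@H](Br)C(C)(C)C(=O)/C1=C\COCc2ccc(OC)cc2 | intermediate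
18 | (1S,3R,5S,6E)-3-bromo-5-(tert-butyldimethylsilyloxy)-6-[2-(4-methoxybenzyloxy)ethylidene]-2,2-dimethylcyclohexan-1-ol | CC(C)(C)[Si](C)(C)O[C@H]1C[C@@H](Br)C(C)(C)[C@@H](O)/C1=C\COCc2ccc(OC)cc2 | intermediate
19 | C5-O-triphenylphosphonium chloride of 18 (configuration as 18) | CC(C)(C)[Si](C)(C)O[C@H]1C[C@@H](Br)C(C)(C)[C@@H](O[P+](c2ccccc2)(c2ccccc2)c2ccccc2)/C1=C\COCc2ccc(OC)cc2.[Cl-] | intermediate
20 | tert-butyl{[(1S,2Z,3R,5R)-5-bromo-3-chloro-2-[2-(4-methoxybenzyloxy)ethylidene]-4,4-dimethylcyclohexyl]oxy}dimethylsilane | CC(C)(C)[Si](C)(C)O[C@H]1C[C@@H](Br)C(C)(C)[C@H](Cl)/C1=C\COCc2ccc(OC)cc2 | intermediate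
21 | (1S,2Z,3R,5R)-5-bromo-3-chloro-2-[2-(4-methoxybenzyloxy)ethylidene]-4,4-dimethylcyclohexan-1-ol | O[C@H]1C[C@@H](Br)C(C)(C)[C@H](Cl)/C1=C\COCc2ccc(OC)cc2 | intermediate
22 | (1S,2Z,3R,5R)-5-bromo-3-chloro-2-[2-(4-methoxybenzyloxy)ethylidene]-4,4-dimethylcyclohexyl acetate | CC(=O)O[C@H]1C[C@@H](Br)C(C)(C)[C@H](Cl)/C1=C\COCc2ccc(OC)cc2 | intermediate
23 | (1S,2Z,3R,5R)-5-bromo-3-chloro-2-(2-hydroxyethylidene)-4,4-dimethylcyclohexyl acetate | CC(=O)O[C@H]1C[C@@H](Br)C(C)(C)[C@H](Cl)/C1=C\CO | intermediate
24 | C8-O-triphenylphosphonium bromide of 23 (configuration as 23) | CC(=O)O[C@H]1C[C@@H](Br)C(C)(C)[C@H](Cl)/C1=C\CO[P+](c2ccccc2)(c2ccccc2)c2ccccc2.[Br-] | intermediate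
25 | (1S,2Z,3R,5R)-5-bromo-2-(2-bromoethylidene)-3-chloro-4,4-dimethylcyclohexyl acetate | CC(=O)O[C@H]1C[C@@H](Br)C(C)(C)[C@H](Cl)/C1=C\CBr | target

## Step count and least certain steps

Total: 15 steps. Longest linear sequence: 15 steps (1 → 25); 3 and 10 enter as purchased.

**Step 8 (key step).** The most likely failure is interception of the copper enolate before it reaches the aldehyde: protonation to the isopropyl ketone, competing 1,2-reduction of the aldehyde, or loss of silanol from the β-silyloxy aldehyde. Poor facial selectivity in the aldol addition comes next, since the bridged transition state is an expectation and not a certainty. The fallback closes the same C3–C4 bond by a samarium Reformatsky-type aldol, in which the enolate is released by reducing a C–Br bond and not by hydride addition. It sets out from 11. RhCl(PPh3)3-catalysed 1,4-hydrosilylation with Et3SiH should turn the isopropenyl enone into the triethylsilyl enol ether F1. NBS in THF at −78 °C should brominate it at C4 to the α-bromo ketone F2. Acetal hydrolysis as in step 7 gives the bromo keto aldehyde F3. SmI2 in THF at −78 °C should then form the samarium enolate and close the ring through a comparable metal-bridged transition state, returning to the route at 15.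

**Step 9.** The likely failure is anti elimination toward C2 (an axial hydrogen there is anti-periplanar to the activated oxygen) overtaking substitution, because the backside of C3 is shielded by the pseudoaxial C4 methyl group; skeletal rearrangement is a lesser risk. The fallback replaces in-flask phosphonium activation by a discrete sulfonate displacement. It sets out from 15: Tf2O and pyridine in CH2Cl2 at −40 °C give the C3 triflate F4, which is displaced by Bu4NBr in toluene at −20 → 0 °C with inversion, returning at 17. The much better leaving group allows a temperature at which elimination is slower, with no base stronger than bromide present.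

**Step 10.** The likely failure is poor facial selectivity of hydride addition: axial delivery creates an equatorial alkoxide that feels A(1,3) strain from C8, which may erode the usual preference. The fallback changes the order so that hydride is delivered intramolecularly from the C3 oxygen. It sets out from 15. Evans–Saksena reduction (Me4NBH(OAc)3, MeCN/AcOH, −25 °C) should give the 1,3-anti diol F5. Corey–Kim conditions (NCS, Me2S, CH2Cl2, −20 → 0 °C), which convert allylic but not saturated alcohols, should give the C5 chloro alcohol F6 with inversion. Appel bromination of the remaining C3 hydroxyl (CBr4, PPh3) returns to the route at 20. This order fixes C5 more reliably but makes both substitutions harder, because the axial C3 oxygen shields the C5 backside, and bromide must then meet the allylic chloride.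

**Step 6.** The likely failure is slow tin-to-palladium transfer at the α-branched, silyloxy-flanked stannane, which would allow protodestannylation and decomposition or polymerisation of the acid chloride. The fallback forms the C5–C6 bond by carbonyl addition and adjusts the oxidation level afterwards. It sets out from 9. I2 in CH2Cl2 at 0 °C gives, with retention, the alkenyl iodide F7. Nozaki–Hiyama–Kishi coupling with methacrolein (CrCl2, NiCl2 cat., DMF) gives the bis-allylic alcohol F8 as a mixture of carbinol epimers. Dess–Martin oxidation (NaHCO3, CH2Cl2) returns to the route at 11.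

## Further compounds

F1 | step 8 | triethylsilyl enol ether of the isobutyryl ketone derived from 11 (O–SiEt3 on C5, C4=C5 bearing both methyls; C1 S, C6=C7 and acetal as in 11) | COC(OC)C[C@H](O[Si](C)(C)C(C)(C)C)/C(C(O[Si](CC)(CC)CC)=C(C)C)=C/COCc1ccc(OC)cc1
F2 | step 8 | α-bromo ketone: 11 with the 2-methylprop-2-enoyl group replaced by 2-bromo-2-methylpropanoyl | COC(OC)C[C@H](O[Si](C)(C)C(C)(C)C)/C(C(=O)C(C)(C)Br)=C/COCc1ccc(OC)cc1
F3 | step 8 | bromo keto aldehyde: 12 with the 2-methylprop-2-enoyl group replaced by 2-bromo-2-methylpropanoyl | O=CC[C@H](O[Si](C)(C)C(C)(C)C)/C(C(=O)C(C)(C)Br)=C/COCc1ccc(OC)cc1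
F4 | step 9 | C3 trifluoromethanesulfonate of 15 (configuration as 15) | CC(C)(C)[Si](C)(C)O[C@H]1C[C@H](OS(=O)(=O)C(F)(F)F)C(C)(C)C(=O)/C1=C\COCc2ccc(OC)cc2
F5 | step 10 | 1,3-anti diol from 15: C3 hydroxyl trans and C5 hydroxyl cis to the C1 silyl ether, C8 cis to C5 | CC(C)(C)[Si](C)(C)O[C@H]1C[C@H](O)C(C)(C)[C@@H](O)/C1=C\COCc2ccc(OC)cc2
F6 | step 10 | C5 chloro alcohol: C3 hydroxyl and C5 chlorine both trans to the C1 silyl ether, C8 cis to C5 | CC(C)(C)[Si](C)(C)O[C@H]1C[C@H](O)C(C)(C)[C@H](Cl)/C1=C\COCc2ccc(OC)cc2
F7 | step 6 | (3S,4Z)-3-(tert-butyldimethylsilyloxy)-4-iodo-1,1-dimethoxy-6-(4-methoxybenzyloxy)hex-4-ene | COC(OC)C[C@H](O[Si](C)(C)C(C)(C)C)/C(I)=C/COCc1ccc(OC)cc1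
F8 | step 6 | bis-allylic alcohol: 11 with the ketone reduced to CH(OH), carbinol epimers, CH2O group cis to the carbinol carbon | COC(OC)C[C@H](O[Si](C)(C)C(C)(C)C)/C(C(O)C(C)=C)=C/COCc1ccc(OC)cc1
A1 | alternative 1 | trans-5-(tert-butyldimethylsilyloxy)-4,4-dimethyl-2-vinylcyclohex-2-en-1-ol | O[C@H]1C[C@H](O[Si](C)(C)C(C)(C)C)C(C)(C)C=C1C=C
A2 | alternative 1 | fused 3,6-dihydro-1,2-dioxine endoperoxide of A1 (peroxide oxygens on C5 and C8, C5–O cis to the C1 hydroxyl, silyl ether trans) | O[C@H]1C[C@H](O[Si](C)(C)C(C)(C)C)C(C)(C)[C@H]2OOCC=C12
A3 | alternative 2 | 5-(tert-butyldimethylsilyloxy)pent-3-yn-2-one | CC(=O)C#CCO[Si](C)(C)C(C)(C)C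
A4 | alternative 2 | 2,2-dimethylpropanedial | O=CC(C)(C)C=O
A5 | alternative 2 | trans-3,5-dihydroxy-4,4-dimethyl-2-[2-(tert-butyldimethylsilyloxy)ethylidene]cyclohexan-1-one (C8 cis to the C5 carbinol) | O=C1C[C@H](O)C(C)(C)[C@@H](O)/C1=C\CO[Si](C)(C)C(C)(C)C
A6 | alternative 3 | 3,8-bis(tert-butyldimethylsilyloxy)-5-(4-methoxybenzyloxy)-4,4-dimethyloct-6-ynal (C3 and C5 configured as in A7) | O=CC[C@H](O[Si](C)(C)C(C)(C)C)C(C)(C)[C@@H](OCc1ccc(OC)cc1)C#CCO[Si](C)(C)C(C)(C)C
A7 | alternative 3 | cyclised tris-silyl ether: C1 triethylsilyl ether (epimeric to the target), C3 silyl ether, C5 4-methoxybenzyl ether, C8 silyl ether, target alkene geometry | CC[Si](CC)(CC)O[C@@H]1C[C@H](O[Si](C)(C)C(C)(C)C)C(C)(C)[C@@H](OCc2ccc(OC)cc2)/C1=C\CO[Si](C)(C)C(C)(C)C
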